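## Structural features

The target is a cembranoid: a fourteen-membered carbocycle (C1–C14) bridged between C1 and C4 by an α-methylene ε-lactone, C15(=C17)–C16(=O)–O–C4, so that the oxepanone shares C1–C4 with the macrocycle (methyls C18 on C4, C19 on C8, C20 on C12). It has four stereocentres, 1R,4R,5S,13S: the quaternary C4 (methyl and lactone oxygen) sits next to the acetoxy carbon C5, and C1 (the ring CH carrying the acrylate) stands 1,3 to the free carbinol C13 across C14. Two E-trisubstituted olefins, C8=C9 and C11=C12, are separated by the doubly allylic C10, and the methyl of C11=C12 sits on C12, next to C13. The fragile groups are the exo-methylene lactone (a Michael acceptor that dislikes bases and nucleophiles), the secondary acetate beside a tertiary acyloxy carbon (acyl migration), the C13 hydroxyl (it could translactonise onto C16 to a six-membered lactone) and the C10 methylene. The real difficulty is closing the large ring while fixing two trisubstituted E-olefins and relating C1 to C4/C5 and to C13 across flexible chains. The key step uses the fact that C11=C12 lies on the far side of the ring from the lactone and is flanked by the C13 carbinol. A C11≡C12 alkyne can therefore be formed by metathesis of two methyl-capped alkyne arms (on C10 and C13), and the C13 hydroxyl can then direct tin to C12 and hydrogen trans onto C11.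

## Logic of the disconnections

26 to 25 and 24: the C12–CH3 bond is cut, then formally C12–Sn and C11–H. An E-olefin with its methyl next to a carbinol is what hydroxyl-directed trans-hydrostannation and methyl-for-tin exchange give, so the olefin geometry problem becomes an alkyne. The forward steps must put tin on C12 only, leave the acrylate and C8=C9 alone, and transfer methyl with retention in the presence of acetate and lactone.

24 to 23 to 22: after the C13 oxygen is silylated, the C11≡C12 bond is cut. This opens the macrocycle at a site remote from every stereocentre and from the lactone and gives an acyclic bis(methylalkyne) in which all four stereocentres already stand. The forward step needs a catalyst that touches only alkynes and a ring closure that beats oligomerisation. 22 and 23 were checked atom by atom against 26; both carry 1R,4R,5S,13S and the E C8=C9 olefin, so no correction is needed. The one refinement is that the silyl ether is put on one step before ring closure and removed with buffered HF, so acetate and methylene lactone never meet basic fluoride.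

22 to 21 to 20 to 18 + 19: the O–Si bond, then the C13–H bond (carbinol to ketone), then C13–C12 are cut. The propargylic centre becomes a reagent-controlled ynone reduction, and the ynone an acyl–alkyne coupling of a thioester. C13 is thus set independently of the other centres and the second alkyne arrives late as a three-carbon gas. The coupling must activate only the thioester beside a lactone and an acetate, and the reduction must take C=O and not the acrylate.

18 to 17 to 16: the acetate is removed and the lactone O–C4 bond is cut to an epoxy acid. The C4/C5 pair corresponds to a trans-epoxide of an E-olefin opened at C4 with inversion, so two stereocentres collapse into one epoxide and the seven-membered ring forms without acylating a tertiary alcohol. The forward step needs attack at the tertiary carbon (seven-membered, exo) and not at C5, and no elimination or hydride shift.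

16 to 15 to 13: the C15=C17 bond and the C16 oxidation level are cut back to a plain β-branched aldehyde. This keeps the acrylate out of the route until just before lactonisation. The methylenation must spare the thioester and the epoxide, and the oxidation must spare the olefin and alkyne.

13 to 10 + 12: the C1–C14 bond is cut as a conjugate addition of an acetate thioester enolate equivalent to an enal. This creates C1 from a linear precursor and leaves the two two-carbon arms on C1 differentiated as aldehyde and thioester. The demands are catalyst-controlled facial selectivity, 1,4- over 1,2-addition and survival of the epoxide. 12 goes back to 11 by enolate silylation.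

10 to 8 + 9, then 8 to 7 to 5 (through 6): the C1=C15 olefin is cut (ylide olefination), then C1 is taken to the nitrile level and C2–C3 is cut as displacement of an activated primary epoxy alcohol by a two-carbon nitrile anion. This returns to an epoxy alcohol. The demand is substitution at C3 without opening the neighbouring epoxide.

5 to 4 to 3 to 1 + 2: the epoxide C–O bonds are cut to an allylic alcohol; its hydroxyl makes the asymmetric epoxidation possible and also guarantees that C4=C5, not C8=C9, is oxidised. The C3–O bond is then cut (allylic oxidation of the E-methyl) and finally C10–C11 (allyl–alkynyl coupling), which reaches commercial materials. The demand is site selectivity in the allylic oxidation.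

## Other disconnections considered

Alternative 1: The cut is the lactone O–C4 bond, made last on an intact carbocycle. In the forward step the fourteen-membered 4S,5S-epoxy acrylic acid A2 is treated with camphorsulfonic acid; the carboxyl oxygen opens the epoxide at C4 with inversion and gives the hydroxy lactone A1.
- In favour: the bond-forming event is the same stereospecific opening used in step 11, so on control of C4/C5 it is the equal of the chosen plan. It is better in one respect: the macrocycle holds acid and epoxide in a fixed relation and the sensitive methylene lactone appears only at the end.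
- Against: it does not say how the ring is closed, so A2 still needs a macrocyclisation, now with an epoxide and a masked acid on board. Inside the ring the activated epoxide faces C8=C9, and transannular cation–olefin cyclisation should compete. The epoxide could not be introduced selectively on a macrocyclic triene, so it must come from the acyclic stage anyway.
- Comparison: mechanistically equal, structurally riskier at the last stage, and no gain in steps because the same operations are only reordered. It is kept as the reserve for step 16.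

Alternative 2: The cut is C4–C5. The acyclic keto aldehyde A4 (methyl ketone at C4, aldehyde at C5) is coupled reductively with TiCl3(DME)1.5 and zinc–copper couple at low temperature to the cis-diol A3, forming the ring and both carbinol centres together.
- In favour: it is the most convergent option. One step builds a ring, a skeletal bond and two stereocentres, which is better than the chosen key step (it sets none). Both E-olefins can be made by ordinary acyclic methods, so on olefin geometry it is the equal of the chosen plan without any hydrostannation.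
- Against: the sense at C4 and C5 relative to C1 and C13 rests only on the conformation of a macrocyclic transition state, with four diols possible. The lactone must then be made by acylating the tertiary C4 hydroxyl in competition with the C5 hydroxyl, and the exo-methylene must be added afterwards by enolate chemistry beside an acetate. A large excess of low-valent titanium must also spare an allylic silyl ether and an enolisable aldehyde.
- Comparison: better in convergence, weaker in stereochemical reliability, and the endgame is longer, so the step count comes out about equal.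

Alternative 3: The cut is C1–C14 by sigmatropic logic. In the sixteen-membered dilactone A6 the C13 ester carbonyl is methylenated with Cp2TiMe2. On heating, the resulting 2-alkoxydiene undergoes Claisen rearrangement: C14–C1 forms, C17–O breaks, and the ring contracts to the enone A5 with the methylene lactone in place.
- In favour: ring closure is an ester bond, generally easier than a C–C macrocyclisation (better). The rearrangement makes a C–C bond, the exo-methylene and the C1 centre at once (better in bond economy). The C11=C12 geometry is fixed in the acyclic acid portion before cyclisation, which equals the chosen plan on geometry and is three steps shorter.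
- Against: A6 has two conjugated ester carbonyls, and nothing guarantees that the titanium reagent picks the C13 enoate over the lactone. The configuration at C1 depends on chair versus boat geometry in a macrocycle and on the geometry of the C1=C15 bond. Reduction at C13 and a silyl-to-acetyl exchange at C5 would follow.
- Comparison: potentially the shortest route, but it carries two uncontrolled selectivities where the chosen key step carries none.

Key step: step 16

Remark: cembrane numbering as defined above is used for the macrocycles; geranyl bromide, propyne, both enantiomers of the imidazolidinone catalyst and the molybdenum alkylidyne are taken as purchasable.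

## Route

Step 1
Reactants: 1 geranyl bromide, (2E)-1-bromo-3,7-dimethylocta-2,6-diene; 2 prop-1-yn-1-ylmagnesium bromide
Product: 3 (5E)-6,10-dimethylundeca-5,9-dien-2-yne
Conditions: CuI (5 mol%), THF, 0 °C to rt
Reagents that add atoms: none
Why: Copper-catalysed allyl–alkynyl coupling of a primary allylic bromide with an alkynyl Grignard reagent; substitution at the unhindered C10 terminus keeps the E geometry of C8=C9 and installs the methyl-capped C11 alkyne at the outset.

Step 2
Reactants: 3 dienyne
Product: 4 (2E,6E)-2,6-dimethylundeca-2,6-dien-9-yn-1-ol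
Conditions: SeO2 (cat.), t-BuOOH, salicylic acid (cat.), CH2Cl2, 0 °C to rt
Reagents that add atoms: tert-butyl hydroperoxide, CC(C)(C)OO
Why: Selenium dioxide allylic oxidation (ene reaction, then [2,3]-shift) goes to the E-methyl of the terminal trisubstituted olefin, as in farnesyl-type polyenes; the C8=C9 olefin is slowed by its propargylic substituent, so C3 should be oxygenated selectively.

Step 3
Reactants: 4 allylic alcohol
Product: 5 [(2S,3S)-2-methyl-3-[(3E)-3-methyloct-3-en-6-yn-1-yl]oxiran-2-yl]methanol
Conditions: Ti(Oi-Pr)4 (cat.), L-(+)-diethyl tartrate (cat.), t-BuOOH, 4 Å MS, CH2Cl2, −20 °C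
Reagents that add atoms: tert-butyl hydroperoxide, CC(C)(C)OO
Why: Sharpless asymmetric epoxidation; only the allylic alcohol olefin C4=C5 reacts, and the L-(+)-tartrate complex delivers oxygen to the face that gives the (2S,3S)-epoxy alcohol, i.e. 4S,5S in cembrane numbering.

Step 4
Reactants: 5 epoxy alcohol
Product: 7 3-[(2S,3S)-2-methyl-3-[(3E)-3-methyloct-3-en-6-yn-1-yl]oxiran-2-yl]propanenitrile, via epoxy triflate 6 (not isolated)
Conditions: Tf2O, 2,6-lutidine, CH2Cl2, −78 °C; then cannulated into LiCH2CN (MeCN, n-BuLi, excess), THF, −78 °C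
Reagents that add atoms: acetonitrile, CC#N; trifluoromethanesulfonic anhydride, O=S(=O)(OS(=O)(=O)C(F)(F)F)C(F)(F)F (its atoms stay only in 6)
Why: SN2 displacement of a primary epoxy triflate by the small cyanomethyl anion forms C2–C3 while the hindered trisubstituted epoxide is not attacked; quenching cold keeps the product anion from cyclising onto the epoxide.

Step 5
Reactants: 7 epoxy nitrile
Product: 8 3-[(2S,3S)-2-methyl-3-[(3E)-3-methyloct-3-en-6-yn-1-yl]oxiran-2-yl]propanal
Conditions: i-Bu2AlH, toluene, −78 °C; aq. KNaC4H4O6 (potassium sodium tartrate)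
Reagents that add atoms: water, O
Why: Partial reduction of a nitrile with diisobutylaluminium hydride and hydrolytic work-up gives the aldehyde; at −78 °C neither the epoxide nor the alkyne is reduced, and the aldehyde is used crude.

Step 6
Reactants: 8 epoxy aldehyde; 9 (triphenylphosphoranylidene)acetaldehyde
Product: 10 (2E)-5-[(2S,3S)-2-methyl-3-[(3E)-3-methyloct-3-en-6-yn-1-yl]oxiran-2-yl]pent-2-enal
Conditions: toluene, 70 °C
Reagents that add atoms: none
Why: Wittig olefination with a stabilised formylmethylene ylide gives the E-enal (C1=C15) under neutral conditions that leave the epoxide intact.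

Step 7
Reactants: 11 S-ethyl ethanethioate
Product: 12 tert-butyl{[1-(ethylsulfanyl)ethenyl]oxy}dimethylsilane
Conditions: LiN(i-Pr)2, THF, −78 °C; TBSCl, DMPU, −78 °C to rt
Reagents that add atoms: tert-butyldimethylsilyl chloride, CC(C)(C)[Si](C)(C)Cl
Why: O-Silylation of the lithium enolate of a thioester gives the silyl ketene thioacetal that serves as the acetate enolate equivalent.

Step 8
Reactants: 10 enal; 12 silyl ketene thioacetal
Product: 13 S-ethyl (3S)-5-[(2S,3S)-2-methyl-3-[(3E)-3-methyloct-3-en-6-yn-1-yl]oxiran-2-yl]-3-(2-oxoethyl)pentanethioate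
Conditions: (2R,5R)-5-benzyl-2-tert-butyl-3-methylimidazolidin-4-one·2,4-dinitrobenzoic acid (20 mol%), CH2Cl2, H2O (2 equiv), −60 °C
Reagents that add atoms: water, O
Why: Organocatalytic Mukaiyama–Michael addition through the E-iminium ion of 10: the benzyl group of the (2R,5R)-catalyst shields one face of C1, so 12 adds to the other and sets C1 as in the target (formally 3S in 13 because the thioester arm ranks first); the buffered medium at low temperature should spare the epoxide.

Step 9
Reactants: 13 aldehyde thioester
Product: 15 S-ethyl (3R)-5-[(2S,3S)-2-methyl-3-[(3E)-3-methyloct-3-en-6-yn-1-yl]oxiran-2-yl]-3-(3-oxoprop-1-en-2-yl)pentanethioate, via Mannich base 14 (not isolated)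
Conditions: CH2=NMe2+ I− (Eschenmoser's salt), Et3N, CH2Cl2, rt
Reagents that add atoms: N,N-dimethylmethyleneiminium iodide, C=[N+](C)C.[I-]
Why: α-Methylenation of an aldehyde by Mannich reaction and loss of dimethylamine; the tertiary amine does not attack the thioester, C1 is β to the aldehyde and cannot epimerise, and its descriptor becomes R only because C15 now ranks first.

Step 10
Reactants: 15 α-methylene aldehyde
Product: 16 (3R)-3-[2-(ethylsulfanyl)-2-oxoethyl]-5-[(2S,3S)-2-methyl-3-[(3E)-3-methyloct-3-en-6-yn-1-yl]oxiran-2-yl]-2-methylidenepentanoic acid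
Conditions: NaClO2, NaH2PO4, 2-methylbut-2-ene, t-BuOH/H2O, 0 °C
Reagents that add atoms: sodium chlorite, [Na+].[O-]Cl=O
Why: Pinnick oxidation turns the 2-substituted acrolein into the acrylic acid; the alkene scavenger removes hypochlorous acid, so the trisubstituted olefin, alkyne and thioester should survive.

Step 11
Reactants: 16 epoxy acrylic acid
Product: 17 S-ethyl 2-[(4R,7R)-7-[(1S,4E)-1-hydroxy-4-methylnon-4-en-7-yn-1-yl]-7-methyl-3-methylidene-2-oxooxepan-4-yl]ethanethioate
Conditions: CSA (10 mol%), CH2Cl2 (5 mM), 0 °C to rt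
Reagents that add atoms: none
Why: Acid-catalysed intramolecular epoxide opening (7-exo): the carboxyl oxygen attacks the tertiary C4, which best carries positive charge, with inversion (4S to 4R), closing the oxepanone and releasing the 5S hydroxyl with retention.

Step 12
Reactants: 17 hydroxy lactone
Product: 18 S-ethyl 2-[(4R,7R)-7-[(1S,4E)-1-(acetyloxy)-4-methylnon-4-en-7-yn-1-yl]-7-methyl-3-methylidene-2-oxooxepan-4-yl]ethanethioate
Conditions: Ac2O, pyridine, DMAP (cat.), CH2Cl2, 0 °C
Reagents that add atoms: acetic anhydride, CC(=O)OC(C)=O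
Why: Acylation of the only free hydroxyl, the secondary C5 alcohol.

Step 13
Reactants: 18 lactone thioester; 19 propyne
Product: 20 (1S,4E)-4-methyl-1-[(2R,5R)-2-methyl-6-methylidene-7-oxo-5-(2-oxopent-3-yn-1-yl)oxepan-2-yl]non-4-en-7-yn-1-yl acetate
Conditions: PdCl2(dppf) (10 mol%), P(2-furyl)3, CuI, Et3N, DMF, 50 °C
Reagents that add atoms: none
Why: Palladium-catalysed, copper-mediated coupling of a thioester with a terminal alkyne (acyl Sonogashira-type ketone synthesis); zerovalent palladium inserts only into the C(O)–S bond, so lactone, acetate and acrylate stay untouched and the methyl-capped C12 alkyne is installed.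

Step 14
Reactants: 20 ynone
Product: 21 (1S,4E)-1-[(2R,5R)-5-[(2S)-2-hydroxypent-3-yn-1-yl]-2-methyl-6-methylidene-7-oxooxepan-2-yl]-4-methylnon-4-en-7-yn-1-yl acetate
Conditions: Ru(p-cymene)[(S,S)-TsNCHPhCHPhNH] (3 mol%), i-PrOH, rt
Reagents that add atoms: none
Why: Noyori-type asymmetric transfer hydrogenation of an alkynyl ketone; with the (S,S)-catalyst the alkynyl group takes the place of the aryl group in the usual model, which gives the 13S alcohol, and the base-free conditions should leave the conjugated lactone alone.

Step 15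
Reactants: 21 propargylic alcohol
Product: 22 (1S,4E)-1-[(2R,5R)-5-[(2S)-2-{[tert-butyl(dimethyl)silyl]oxy}pent-3-yn-1-yl]-2-methyl-6-methylidene-7-oxooxepan-2-yl]-4-methylnon-4-en-7-yn-1-yl acetate
Conditions: TBSOTf, 2,6-lutidine, CH2Cl2, −78 °C
Reagents that add atoms: tert-butyldimethylsilyl trifluoromethanesulfonate, CC(C)(C)[Si](C)(C)OS(=O)(=O)C(F)(F)F
Why: Silylation removes the only protic group before alkyne metathesis and blocks translactonisation onto C16.

Step 16
Reactants: 22 bis(methylalkyne)
Product: 23 (1R,4R,5S,13S,8E)-5-acetoxy-13-[(tert-butyldimethylsilyl)oxy]-20-norcembra-8,15(17)-dien-11-yn-16,4-olide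
Conditions: [Mo(≡C-C6H4-4-OMe)(OSiPh3)3] (20 mol%), 5 Å MS, toluene (2 mM), 80 °C
Reagents that add atoms: none
Why: The alkylidyne adds across one methyl-capped alkyne of 22 in a [2+2] step to a metallacyclobutadiene, which opens the other way and loads the substrate onto molybdenum; the new alkylidyne then takes the second methyl alkyne intramolecularly, and cycloreversion releases 23 and an ethylidyne that ends as but-2-yne. The closest known reaction type is ring-closing alkyne metathesis of α,ω-bis(methylalkynes) to macrocyclic cycloalkynes with silanolate-supported hexavalent molybdenum alkylidynes. One ring is closed, the fourteen-membered carbocycle, by end-to-end macrocyclisation through the new endocyclic C11≡C12 bond; a ring of this size holds the linear C10–C11≡C12–C13 unit without undue strain. No stereocentre is formed, and C1, C4, C5 and C13 cannot epimerise under these neutral conditions. The step needs chemoselectivity for the two alkynes; the alkylidyne does not engage the exo-methylene, the C8=C9 olefin, the acetate or the lactone, and the silyl ether keeps the propargylic oxygen from exchanging with the silanolate ligands. It also needs ring closure over oligomerisation, which millimolar dilution and the 5 Å sieves (they take up but-2-yne) should secure, since the equilibrium is pulled toward the ring and oligomers can be cut back.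

Step 17
Reactants: 23 silyl ether cycloalkyne
Product: 24 (1R,4R,5S,13S,8E)-5-acetoxy-13-hydroxy-20-norcembra-8,15(17)-dien-11-yn-16,4-olide
Conditions: HF·pyridine, pyridine, THF, 0 °C to rt
Reagents that add atoms: none
Why: Fluoride cleavage of the silyl ether under buffered, non-basic conditions, so the acetate should not migrate and the lactone should not open.

Step 18
Reactants: 24 propargylic alcohol
Product: 25 (1R,4R,5S,13S,8E,11Z)-5-acetoxy-13-hydroxy-12-(tributylstannyl)-20-norcembra-8,11,15(17)-trien-16,4-olide
Conditions: [Cp*RuCl]4 (5 mol%), Bu3SnH, CH2Cl2, rt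
Reagents that add atoms: tributyltin hydride, CCCC[SnH](CCCC)CCCC
Why: Ruthenium-catalysed trans-hydrostannation; hydrogen bonding of the C13 hydroxyl to the chloride ligand steers tin to the proximal C12 and hydrogen trans onto C11, which places C13 and C10 trans across the new olefin, and the catalyst is selective for alkynes over the acrylate and C8=C9.

Step 19
Reactants: 25 alkenylstannane
Product: 26 (1R,4R,5S,13S,8E,11E)-5-acetoxy-13-hydroxycembra-8,11,15(17)-trien-16,4-olide
Conditions: MeI, Pd(PPh3)4, copper thiophene-2-carboxylate (CuTC), [Bu4N][Ph2PO2], DMF, rt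
Reagents that add atoms: iodomethane, CI
Why: Copper-assisted Stille-type methylation of the alkenylstannane with retention of geometry gives the E-trisubstituted C11=C12 olefin; the phosphinate salt takes up tin, and the free alcohol, acetate and lactone are tolerated.

## Compound list

1 | geranyl bromide, (2E)-1-bromo-3,7-dimethylocta-2,6-diene | CC(C)=CCC/C(C)=C/CBr | starting material
2 | prop-1-yn-1-ylmagnesium bromide | CC#C[Mg]Br | starting material
3 | (5E)-6,10-dimethylundeca-5,9-dien-2-yne | CC#CC/C=C(\C)CCC=C(C)C | intermediate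
4 | (2E,6E)-2,6-dimethylundeca-2,6-dien-9-yn-1-ol | OC/C(C)=C/CC/C(C)=C/CC#CC | intermediate
5 | [(2S,3S)-2-methyl-3-[(3E)-3-methyloct-3-en-6-yn-1-yl]oxiran-2-yl]methanol | OC[C@]1(C)O[C@H]1CC/C(C)=C/CC#CC | intermediate
6 | [(2S,3S)-2-methyl-3-[(3E)-3-methyloct-3-en-6-yn-1-yl]oxiran-2-yl]methyl trifluoromethanesulfonate | O=S(=O)(OC[C@]1(C)O[C@H]1CC/C(C)=C/CC#CC)C(F)(F)F | intermediate
7 | 3-[(2S,3S)-2-methyl-3-[(3E)-3-methyloct-3-en-6-yn-1-yl]oxiran-2-yl]propanenitrile | N#CCC[C@]1(C)O[C@H]1CC/C(C)=C/CC#CC | intermediate
8 | 3-[(2S,3S)-2-methyl-3-[(3E)-3-methyloct-3-en-6-yn-1-yl]oxiran-2-yl]propanal | O=CCC[C@]1(C)O[C@H]1CC/C(C)=C/CC#CC | intermediate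
9 | (triphenylphosphoranylidene)acetaldehyde | O=CC=P(c1ccccc1)(c1ccccc1)c1ccccc1 | starting material
10 | (2E)-5-[(2S,3S)-2-methyl-3-[(3E)-3-methyloct-3-en-6-yn-1-yl]oxiran-2-yl]pent-2-enal | O=C/C=C/CC[C@]1(C)O[C@H]1CC/C(C)=C/CC#CC | intermediate
11 | S-ethyl ethanethioate | CCSC(C)=O | starting material
12 | tert-butyl{[1-(ethylsulfanyl)ethenyl]oxy}dimethylsilane | C=C(SCC)O[Si](C)(C)C(C)(C)C | intermediate
13 | S-ethyl (3S)-5-[(2S,3S)-2-methyl-3-[(3E)-3-methyloct-3-en-6-yn-1-yl]oxiran-2-yl]-3-(2-oxoethyl)pentanethioate | CCSC(=O)C[C@H](CC=O)CC[C@]1(C)O[C@H]1CC/C(C)=C/CC#CC | intermediate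
14 | S-ethyl (3R)-3-[1-(dimethylamino)-3-oxopropan-2-yl]-5-[(2S,3S)-2-methyl-3-[(3E)-3-methyloct-3-en-6-yn-1-yl]oxiran-2-yl]pentanethioate (both epimers at the aminomethyl-bearing carbon) | CCSC(=O)C[C@H](C(CN(C)C)C=O)CC[C@]1(C)O[C@H]1CC/C(C)=C/CC#CC | intermediate
15 | S-ethyl (3R)-5-[(2S,3S)-2-methyl-3-[(3E)-3-methyloct-3-en-6-yn-1-yl]oxiran-2-yl]-3-(3-oxoprop-1-en-2-yl)pentanethioate | CCSC(=O)C[C@H](C(=C)C=O)CC[C@]1(C)O[C@H]1CC/C(C)=C/CC#CC | intermediate
16 | (3R)-3-[2-(ethylsulfanyl)-2-oxoethyl]-5-[(2S,3S)-2-methyl-3-[(3E)-3-methyloct-3-en-6-yn-1-yl]oxiran-2-yl]-2-methylidenepentanoic acid | CCSC(=O)C[C@H](C(=C)C(=O)O)CC[C@]1(C)O[C@H]1CC/C(C)=C/CC#CC | intermediate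
17 | S-ethyl 2-[(4R,7R)-7-[(1S,4E)-1-hydroxy-4-methylnon-4-en-7-yn-1-yl]-7-methyl-3-methylidene-2-oxooxepan-4-yl]ethanethioate | C=C1C(=O)O[C@@](C)([C@@H](O)CC/C(C)=C/CC#CC)CC[C@@H]1CC(=O)SCC | intermediate
18 | S-ethyl 2-[(4R,7R)-7-[(1S,4E)-1-(acetyloxy)-4-methylnon-4-en-7-yn-1-yl]-7-methyl-3-methylidene-2-oxooxepan-4-yl]ethanethioate | C=C1C(=O)O[C@@](C)([C@@H](OC(C)=O)CC/C(C)=C/CC#CC)CC[C@@H]1CC(=O)SCC | intermediate
19 | propyne | CC#C | starting material
20 | (1S,4E)-4-methyl-1-[(2R,5R)-2-methyl-6-methylidene-7-oxo-5-(2-oxopent-3-yn-1-yl)oxepan-2-yl]non-4-en-7-yn-1-yl acetate | C=C1C(=O)O[C@@](C)([C@@H](OC(C)=O)CC/C(C)=C/CC#CC)CC[C@@H]1CC(=O)C#CC | intermediate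
21 | (1S,4E)-1-[(2R,5R)-5-[(2S)-2-hydroxypent-3-yn-1-yl]-2-methyl-6-methylidene-7-oxooxepan-2-yl]-4-methylnon-4-en-7-yn-1-yl acetate | C=C1C(=O)O[C@@](C)([C@@H](OC(C)=O)CC/C(C)=C/CC#CC)CC[C@@H]1C[C@H](O)C#CC | intermediate
22 | (1S,4E)-1-[(2R,5R)-5-[(2S)-2-{[tert-butyl(dimethyl)silyl]oxy}pent-3-yn-1-yl]-2-methyl-6-methylidene-7-oxooxepan-2-yl]-4-methylnon-4-en-7-yn-1-yl acetate | C=C1C(=O)O[C@@](C)([C@@H](OC(C)=O)CC/C(C)=C/CC#CC)CC[C@@H]1C[C@H](O[Si](C)(C)C(C)(C)C)C#CC | intermediate
23 | (1R,4R,5S,13S,8E)-5-acetoxy-13-[(tert-butyldimethylsilyl)oxy]-20-norcembra-8,15(17)-dien-11-yn-16,4-olide | C=C1C(=O)O[C@]2(C)CC[C@@H]1C[C@H](O[Si](C)(C)C(C)(C)C)C#CC/C=C(\C)CC[C@@H]2OC(C)=O | intermediate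
24 | (1R,4R,5S,13S,8E)-5-acetoxy-13-hydroxy-20-norcembra-8,15(17)-dien-11-yn-16,4-olide | C=C1C(=O)O[C@]2(C)CC[C@@H]1C[C@H](O)C#CC/C=C(\C)CC[C@@H]2OC(C)=O | intermediate
25 | (1R,4R,5S,13S,8E,11Z)-5-acetoxy-13-hydroxy-12-(tributylstannyl)-20-norcembra-8,11,15(17)-trien-16,4-olide | C=C1C(=O)O[C@]2(C)CC[C@@H]1C[C@H](O)/C([Sn](CCCC)(CCCC)CCCC)=C/C/C=C(\C)CC[C@@H]2OC(C)=O | intermediate
26 | (1R,4R,5S,13S,8E,11E)-5-acetoxy-13-hydroxycembra-8,11,15(17)-trien-16,4-olide | C=C1C(=O)O[C@]2(C)CC[C@@H]1C[C@H](O)/C(C)=C/C/C=C(\C)CC[C@@H]2OC(C)=O | target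

## Step count and least certain steps

Total: 19 steps. Longest linear sequence: 18 steps (steps 1–6 and 8–19, from 1); step 7 is a one-step side branch.

Step 16 (key step). The most likely failure is oligomerisation and stalling. The C12 alkyne sits beside the bulky silyloxy group and the preformed oxepanone fixes the directions in which the two arms leave C1 and C4, so intermolecular metathesis may outrun closure while the catalyst slowly decays. The fallback moves ring closure ahead of lactonisation, so that a flexible open chain is cyclised and the lactone is then formed across the ring. It sets out from 16 and returns at 23.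
- Esterification with Me3SiCHN2 (toluene/MeOH) should give the methyl ester F1.
- Coupling with 19 as in step 13 should give the ynone F2, transfer hydrogenation as in step 14 the 13S alcohol F3, and silylation as in step 15 the silyl ether F4.
- Alkyne metathesis under the conditions of step 16 should close the macrocyclic epoxy ester F5.
- Me3SnOH (1,2-dichloroethane, 70 °C) should free the epoxy acid F6.
- Camphorsulfonic acid in dilute CH2Cl2 should give the hydroxy lactone F7 by the same inversion at C4 as in step 11.
- Acetylation as in step 12 gives 23.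

Step 8. The most likely failures are poor facial selectivity with an unsubstituted acetate nucleophile, competing 1,2-addition, and slow acid-induced opening of the epoxide during a long run at low temperature. The fallback replaces catalyst control by an auxiliary and sets out from 8, returning at 15.
- Olefination of 8 with diethyl {2-oxo-2-[(4S)-2-oxo-4-phenyl-1,3-oxazolidin-3-yl]ethyl}phosphonate (LiCl, i-Pr2NEt, MeCN) should give the E-enoyl imide F8.
- The cuprate from tert-butyl[(2-bromoprop-2-en-1-yl)oxy]dimethylsilane (t-BuLi, then MgBr2·OEt2, then CuBr·SMe2, THF, −78 to −40 °C) should add to the magnesium-chelated imide from the face opposite the phenyl group and give the adduct F9 with C1 as in the target.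
- LiSEt (THF, 0 °C) should displace the auxiliary and give the thioester F10.
- Bu4NF buffered with AcOH should free the allylic alcohol F11.
- MnO2 (CH2Cl2) should oxidise it to 15.

Step 4. The most likely failures are attack of the basic nucleophile on the epoxide, sluggish substitution at a carbon next to a fully substituted centre, and cyclisation of the deprotonated product nitrile onto the epoxide. The fallback builds C2–C3 by olefination and conjugate reduction and sets out from 5, returning at 8.
- Oxidation with SO3·pyridine, DMSO and i-Pr2NEt should give the epoxy aldehyde F12.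
- Wittig reaction with 9 should give the epoxy enal F13.
- Iminium-catalysed transfer hydrogenation (diethyl 2,6-dimethyl-1,4-dihydropyridine-3,5-dicarboxylate, dibenzylammonium trifluoroacetate cat., THF, rt) should reduce only the conjugated C2=C3 bond and give 8.

Step 2. The most likely failures are loss of site selectivity, with oxidation at C7 or at the doubly activated C10 of the skipped enyne, and over-oxidation to the enal. The fallback oxidises while an allylic acetate deactivates C8=C9 and brings in the alkyne afterwards; it sets out from 1 and returns at 5.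
- KOAc in DMF should give geranyl acetate F14.
- SeO2/t-BuOOH should then give the hydroxy acetate F15.
- Epoxidation as in step 3 should give the epoxy alcohol acetate F16.
- Stille-type allylic substitution with tributyl(prop-1-yn-1-yl)stannane (Pd2(dba)3, LiCl, DMF) at the unhindered C10 terminus should give 5.

## Further compounds

F1 | step 16 | methyl (3R)-3-[2-(ethylsulfanyl)-2-oxoethyl]-5-[(2S,3S)-2-methyl-3-[(3E)-3-methyloct-3-en-6-yn-1-yl]oxiran-2-yl]-2-methylidenepentanoate | CCSC(=O)C[C@H](C(=C)C(=O)OC)CC[C@]1(C)O[C@H]1CC/C(C)=C/CC#CC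
F2 | step 16 | methyl (3R)-5-[(2S,3S)-2-methyl-3-[(3E)-3-methyloct-3-en-6-yn-1-yl]oxiran-2-yl]-2-methylidene-3-(2-oxopent-3-yn-1-yl)pentanoate | CC#CC(=O)C[C@H](C(=C)C(=O)OC)CC[C@]1(C)O[C@H]1CC/C(C)=C/CC#CC
F3 | step 16 | methyl (3R)-3-[(2S)-2-hydroxypent-3-yn-1-yl]-5-[(2S,3S)-2-methyl-3-[(3E)-3-methyloct-3-en-6-yn-1-yl]oxiran-2-yl]-2-methylidenepentanoate | CC#C[C@@H](O)C[C@H](C(=C)C(=O)OC)CC[C@]1(C)O[C@H]1CC/C(C)=C/CC#CC
F4 | step 16 | methyl (3R)-3-[(2S)-2-{[tert-butyl(dimethyl)silyl]oxy}pent-3-yn-1-yl]-5-[(2S,3S)-2-methyl-3-[(3E)-3-methyloct-3-en-6-yn-1-yl]oxiran-2-yl]-2-methylidenepentanoate | CC#C[C@@H](O[Si](C)(C)C(C)(C)C)C[C@H](C(=C)C(=O)OC)CC[C@]1(C)O[C@H]1CC/C(C)=C/CC#CC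
F5 | step 16 | methyl 2-[(1R,4S,5S,13S,8E)-13-[(tert-butyldimethylsilyl)oxy]-4,5-epoxy-20-norcembr-8-en-11-yn-1-yl]prop-2-enoate (cembrane numbering) | COC(=O)C(=C)[C@@H]1CC[C@]2(C)O[C@H]2CC/C(C)=C/CC#C[C@@H](O[Si](C)(C)C(C)(C)C)C1
F6 | step 16 | 2-[(1R,4S,5S,13S,8E)-13-[(tert-butyldimethylsilyl)oxy]-4,5-epoxy-20-norcembr-8-en-11-yn-1-yl]prop-2-enoic acid (cembrane numbering) | OC(=O)C(=C)[C@@H]1CC[C@]2(C)O[C@H]2CC/C(C)=C/CC#C[C@@H](O[Si](C)(C)C(C)(C)C)C1
F7 | step 16 | (1R,4R,5S,13S,8E)-13-[(tert-butyldimethylsilyl)oxy]-5-hydroxy-20-norcembra-8,15(17)-dien-11-yn-16,4-olide | C=C1C(=O)O[C@]2(C)CC[C@@H]1C[C@H](O[Si](C)(C)C(C)(C)C)C#CC/C=C(\C)CC[C@@H]2O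
F8 | step 8 | (4S)-3-[(2E)-5-[(2S,3S)-2-methyl-3-[(3E)-3-methyloct-3-en-6-yn-1-yl]oxiran-2-yl]pent-2-enoyl]-4-phenyl-1,3-oxazolidin-2-one | O=C1OC[C@H](c2ccccc2)N1C(=O)/C=C/CC[C@]3(C)O[C@H]3CC/C(C)=C/CC#CC
F9 | step 8 | (4S)-3-[(3R)-3-(3-{[tert-butyl(dimethyl)silyl]oxy}prop-1-en-2-yl)-5-[(2S,3S)-2-methyl-3-[(3E)-3-methyloct-3-en-6-yn-1-yl]oxiran-2-yl]pentanoyl]-4-phenyl-1,3-oxazolidin-2-one | O=C1OC[C@H](c2ccccc2)N1C(=O)C[C@H](C(=C)CO[Si](C)(C)C(C)(C)C)CC[C@]3(C)O[C@H]3CC/C(C)=C/CC#CC
F10 | step 8 | S-ethyl (3R)-3-(3-{[tert-butyl(dimethyl)silyl]oxy}prop-1-en-2-yl)-5-[(2S,3S)-2-methyl-3-[(3E)-3-methyloct-3-en-6-yn-1-yl]oxiran-2-yl]pentanethioate | CCSC(=O)C[C@H](C(=C)CO[Si](C)(C)C(C)(C)C)CC[C@]1(C)O[C@H]1CC/C(C)=C/CC#CC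
F11 | step 8 | S-ethyl (3R)-3-(3-hydroxyprop-1-en-2-yl)-5-[(2S,3S)-2-methyl-3-[(3E)-3-methyloct-3-en-6-yn-1-yl]oxiran-2-yl]pentanethioate | CCSC(=O)C[C@H](C(=C)CO)CC[C@]1(C)O[C@H]1CC/C(C)=C/CC#CC
F12 | step 4 | (2R,3S)-2-methyl-3-[(3E)-3-methyloct-3-en-6-yn-1-yl]oxirane-2-carbaldehyde | O=C[C@]1(C)O[C@H]1CC/C(C)=C/CC#CC
F13 | step 4 | (2E)-3-[(2S,3S)-2-methyl-3-[(3E)-3-methyloct-3-en-6-yn-1-yl]oxiran-2-yl]prop-2-enal | O=C/C=C/[C@]1(C)O[C@H]1CC/C(C)=C/CC#CC
F14 | step 2 | geranyl acetate, (2E)-3,7-dimethylocta-2,6-dien-1-yl acetate | CC(C)=CCC/C(C)=C/COC(C)=O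
F15 | step 2 | (2E,6E)-8-hydroxy-3,7-dimethylocta-2,6-dien-1-yl acetate | CC(=O)OC/C=C(\C)CC/C=C(\C)CO
F16 | step 2 | (2E)-5-[(2S,3S)-3-(hydroxymethyl)-3-methyloxiran-2-yl]-3-methylpent-2-en-1-yl acetate | OC[C@]1(C)O[C@H]1CC/C(C)=C/COC(C)=O
A1 | alternative 1 | (1R,4R,5S,13S,8E,11E)-13-[(tert-butyldimethylsilyl)oxy]-5-hydroxycembra-8,11,15(17)-trien-16,4-olide | C=C1C(=O)O[C@]2(C)CC[C@@H]1C[C@H](O[Si](C)(C)C(C)(C)C)/C(C)=C/C/C=C(\C)CC[C@@H]2O
A2 | alternative 1 | 2-[(1R,4S,5S,13S,8E,11E)-13-[(tert-butyldimethylsilyl)oxy]-4,5-epoxycembra-8,11-dien-1-yl]prop-2-enoic acid (cembrane numbering) | C=C(C(=O)O)[C@@H]1CC[C@]2(C)O[C@H]2CC/C(C)=C/C/C=C(\C)[C@@H](O[Si](C)(C)C(C)(C)C)C1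
A3 | alternative 2 | methyl 2-[(1R,4R,5S,13S,8E,11E)-13-[(tert-butyldimethylsilyl)oxy]-4,5-dihydroxycembra-8,11-dien-1-yl]acetate (cis-4,5-diol, cembrane numbering, C15 as CH2) | COC(=O)C[C@H]1C[C@H](O[Si](C)(C)C(C)(C)C)/C(C)=C/C/C=C(\C)CC[C@H](O)[C@](C)(O)CC1
A4 | alternative 2 | methyl (3R,5S,6E,9E)-5-[(tert-butyldimethylsilyl)oxy]-6,10-dimethyl-13-oxo-3-(3-oxobutyl)trideca-6,9-dienoate | COC(=O)C[C@H](CCC(C)=O)C[C@H](O[Si](C)(C)C(C)(C)C)/C(C)=C/C/C=C(\C)CCC=O
A5 | alternative 3 | (1R,4R,5S,8E,11E)-5-[(tert-butyldimethylsilyl)oxy]-13-oxocembra-8,11,15(17)-trien-16,4-olide | C=C1C(=O)O[C@]2(C)CC[C@@H]1CC(=O)/C(C)=C/C/C=C(\C)CC[C@@H]2O[Si](C)(C)C(C)(C)C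
A6 | alternative 3 | sixteen-membered dilactone: (4R,5S,8E,11E)-5-[(tert-butyldimethylsilyl)oxy] C13 enoate esterified with C17 of the 1(15)-alkylidene 16,4-oxepanone (cembrane numbering, C14 absent) | C/C1=C\C/C=C(\C)CC[C@H](O[Si](C)(C)C(C)(C)C)[C@@]2(C)CC/C=C(/COC1=O)C(=O)O2
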